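The runs were computed for substances that don't exist; the scatter is artificial.

The north run shows the shape of the problem, and it is a matter of amounts: target is counted against the substrate charged, and the catalyst is charged at 0.5 mol% of it.

| flask | substrate | free catalyst | temperature | remark | time |
|---|---|---|---|---|---|
| north | 0.75 M | 0.5 mol% | 78 °C | run made earlier |  |
| south | 1.1 M | 0.5 mol% | 94 °C | run made earlier |  |
| north-east | 1.5 M | 1 mol% | 78 °C | run made earlier |  |
| teal | 1.5 M | 0.5 mol% | 70 °C |  | 8.0 d |
| grey | 1.5 M | 0.5 mol% | 100 °C |  | 8.0 d |

- north (time / d: target / %): 2.08: 9.8; 4.00: 14.6; 6.00: 17.6; 8.00: 18.4
- south (time / d: target / %): 0.625: 11.1; 1.25: 15.4; 1.67: 16.7; 2.50: 18.7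
- north-east (time / d: target / %): 2.08: 21.3; 4.00: 27.4; 6.00: 29.5; 8.00: 30.5

(standard deviation of a reading: 0.5 percentage points)

- the flask with the highest amount of target, in percent of the substrate charged ("all alike" if they lie within 1.5 percentage points) (teal / grey / all alike)
- final target, as a percentage of the substrate charged, in teal
- final target, as a percentage of the substrate charged, in grey

Target in the north run gains 9.8% by 2.08 d, but only 0.8 percentage points between 6.00 d and 8.00 d, so the pace at the end is far lower than at the start. Two readings of this stall are open. One takes it as a balance between substrate and target, whose height moves with concentration and temperature. The other counts the turnover number n, the target made per catalyst charged, which is the percentage of target divided by the loading: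

n = 18.4% / 0.5 mol% = 36.8

South gives 37.4 and north-east 30.5. The north-east count is lower than the north count, so n is no constant across these two runs, which differ in loading and in concentration. At equal loading, though, n from the north run predicts the south run:

target = n × 0.5 mol% = 18.4%

South reads 18.7% at 2.50 d, a gap of 0.3 points, which is less than the scatter of 0.5 points, although south differs in temperature and concentration. A balance can match south too, by taking its temperature dependence from south, so that match is no check. The count took nothing from south. This reckoning therefore commits to about 18.4% in both teal and grey, which share the loading, and so to no clear difference between them.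

The forecast keeps the balance: “Catalyst therefore seems to change the rate, not the endpoint”. It gives teal 27% (23% to 30.5%) and grey 23% (21% to 25%), with teal highest. For grey it stands 4.6 points above the count.

The flasks give 22.4% in teal and 16.3% in grey, so teal is highest.

    substrate + free catalyst ⇌ free catalyst + target (K = 0.989, k = 0.0547 /M/min, Ea = 67.0 kJ/mol, ΔH = −23.0 kJ/mol)
    substrate → side product (k = 4.27 × 10⁻⁴ /min, Ea = 122 kJ/mol)
    2 free catalyst → spent catalyst (k = 0.120 /M/min, Ea = 60.0 kJ/mol)
    (constants at 100 °C)

The count comes to 44.8 in teal and 32.6 in grey, the grey count lying below n. Within grey it falls with time, from 36.8 at 4.00 d to 32.6 at 8.00 d, when side product stands at 82.4%. The neighbouring flask, a repeat of grey at 125 °C, counts 6.77, far below grey. That neighbouring flask ends with target at 3.38% and side product at 96.6%.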